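**Assumptions (stated once):**
- The target is the (2S,3R)-butyl acetate, C8 = S and C8′ = R in lignan numbering. I checked both centres from the SMILES.
- The two carbenoids, (R)-configured at the lithiated carbon, are made with the (+)-sparteine surrogate. Each 1,2-metallate shift is taken to go with retention at the migrating carbon and inversion at the C–O carbon. If this assignment is wrong, both homologations flip together. Using (−)-sparteine for both then gives the correct absolute configuration, and the relative configuration is unaffected.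
- Homosyringic acid, homovanillyl alcohol, MeBpin, ClCH₂I and TIBCl are commercial.

## Retrosynthetic overview
1. The target is the 9-OAc, bis-phenol. It comes from acetylation and then hydrogenolysis of the two aryl benzyl ethers of primary alcohol **13**.
2. Alcohol **13** comes from oxidation of primary alkyl-Bpin **12**. **12** comes from one-carbon homologation (LiCH₂Cl) of secondary boronic ester **10**.
3. Both stereocentres come from an iterative Hoppe–Aggarwal lithiation–borylation "assembly line".
   - MeBpin plus the carbenoid from the homosyringyl TIB ester gives the C8′ centre.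
   - The resulting Bpin plus the carbenoid from the homovanillyl TIB ester gives the C8 centre.
   - The same (+)-sparteine surrogate is used for both, and every C–C bond forms by a stereospecific 1,2-metallate shift.
4. No ring is formed. The target is acyclic, and both arenes are carried in from commercial arylethanol precursors.

## Route

**Step 1**
Reactants: **1** 4-hydroxy-3,5-dimethoxyphenylacetic acid
Product: **2** 2-(4-hydroxy-3,5-dimethoxyphenyl)ethanol
Conditions: BH₃·THF, THF, 0 °C → rt; MeOH quench
Reagents that add atoms: none (BH₃ delivers hydride only)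
Why: Borane reduces carboxylic acids chemoselectively in the presence of the free phenol (hydride reduction of a carboxylic acid); no stereocentre is involved.

**Step 2**
Reactants: **2**
Product: **3** 2-(4-benzyloxy-3,5-dimethoxyphenyl)ethanol
Conditions: BnBr, K₂CO₃, acetone, 60 °C
Reagents that add atoms: benzyl bromide, BrCc1ccccc1
Why: The phenol is far more acidic than the primary alcohol, so Williamson O-benzylation is selective for it. The benzyl ether is a phenol protecting group that tolerates RLi and is removed neutrally at the end.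

**Step 3**
Reactants: **4** homovanillyl alcohol (2-(4-hydroxy-3-methoxyphenyl)ethanol)
Product: **5** 2-(4-benzyloxy-3-methoxyphenyl)ethanol
Conditions: BnBr, K₂CO₃, acetone, 60 °C
Reagents that add atoms: benzyl bromide, BrCc1ccccc1
Why: Same chemoselective phenol Williamson benzylation as Step 2.

**Step 4**
Reactants: **3**
Product: **6** 2-(4-benzyloxy-3,5-dimethoxyphenyl)ethyl 2,4,6-triisopropylbenzoate
Conditions: TIBCl, Et₃N, DMAP (cat.), CH₂Cl₂, 0 °C → rt
Reagents that add atoms: 2,4,6-triisopropylbenzoyl chloride, CC(C)c1cc(C(C)C)c(C(=O)Cl)c(C(C)C)c1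
Why: Acylation gives the hindered benzoate that is the configurationally stable lithiation–borylation carbenoid precursor.

**Step 5**
Reactants: **5**
Product: **7** 2-(4-benzyloxy-3-methoxyphenyl)ethyl 2,4,6-triisopropylbenzoate
Conditions: TIBCl, Et₃N, DMAP (cat.), CH₂Cl₂, 0 °C → rt
Reagents that add atoms: TIBCl, CC(C)c1cc(C(C)C)c(C(=O)Cl)c(C(C)C)c1
Why: Same acylation as Step 4.

**Step 6 (C8′ stereocentre)**
Reactants: **6**; **8** methylboronic acid pinacol ester (MeBpin)
Product: **9** (R)-2-[1-(4-benzyloxy-3,5-dimethoxyphenyl)propan-2-yl]-4,4,5,5-tetramethyl-1,3,2-dioxaborolane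
Conditions: s-BuLi, (+)-sparteine surrogate, Et₂O, −78 °C, 5 h; then **8**, −78 °C → rt
Reagents that add atoms: none (**8** is the numbered reactant)
Why: Lithiation–borylation. The chiral base removes the pro-R α-H of the TIB ester, giving a configurationally stable (R)-carbenoid. Boronate formation followed by a 1,2-shift of Me from B to C with displacement of TIBO⁻ fixes the new C–Me centre as (R) at the carbon that becomes C8′.

**Step 7 (C8 stereocentre, C8–C8′ bond)**
Reactants: **9**; **7**
Product: **10** pinacol boronate of (2S,3R)-1-(4-benzyloxy-3-methoxyphenyl)-4-(4-benzyloxy-3,5-dimethoxyphenyl)-3-methylbutan-2-yl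
Conditions: **7**, s-BuLi, (+)-sparteine surrogate, Et₂O, −78 °C; then **9**, −78 °C → rt; then MgBr₂·OEt₂, THF, 40 °C
Reagents that add atoms: none
Why: Second lithiation–borylation. The (R)-carbenoid from **7** is attacked by the chiral secondary boronic ester, and the 1,2-shift moves C8′ to C8 with retention at C8′ and inversion at carbenoid carbon. The configuration at C8 is set by the reagent, so the relative configuration (2S,3R) is controlled by using the same-handed carbenoid in both homologations, and MgBr₂ drives the hindered shift.

**Step 8**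
Reactants: **10**; **11** chloroiodomethane
Product: **12** pinacol boronate of (2S,3R)-2-(4-benzyloxy-3-methoxybenzyl)-4-(4-benzyloxy-3,5-dimethoxyphenyl)-3-methylbutyl (primary CH₂Bpin)
Conditions: **11**, n-BuLi (generates LiCH₂Cl in situ), THF, −78 °C → rt
Reagents that add atoms: none (**11** is the numbered reactant)
Why: Matteson-type homologation with LiCH₂Cl. The secondary alkyl group migrates from B to CH₂ with retention, so C8 keeps its configuration and becomes C9–CH₂Bpin.

**Step 9**
Reactants: **12**
Product: **13** (2S,3R)-2-(4-benzyloxy-3-methoxybenzyl)-4-(4-benzyloxy-3,5-dimethoxyphenyl)-3-methylbutan-1-ol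
Conditions: 30% H₂O₂, 3 M NaOH, THF, 0 °C → rt
Reagents that add atoms: hydrogen peroxide, OO (supplies the OH oxygen)
Why: Oxidation of a C–B bond to C–OH proceeds with retention, and the stereocentres are not benzylic or acidic, so they are not scrambled.

**Step 10**
Reactants: **13**
Product: **14** (2S,3R)-2-(4-benzyloxy-3-methoxybenzyl)-4-(4-benzyloxy-3,5-dimethoxyphenyl)-3-methylbutyl acetate
Conditions: Ac₂O, pyridine, DMAP (cat.), CH₂Cl₂, rt
Reagents that add atoms: acetic anhydride, CC(=O)OC(C)=O
Why: Acylation of the only free OH; both phenols are protected.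

**Step 11**
Reactants: **14**
Product: **15** target, (2S,3R)-4-(4-hydroxy-3,5-dimethoxyphenyl)-2-(4-hydroxy-3-methoxybenzyl)-3-methylbutyl acetate
Conditions: H₂ (1 atm), 10% Pd/C, EtOAc, rt
Reagents that add atoms: none (hydrogen only; toluene is lost)
Why: Catalytic hydrogenolysis of the two aryl benzyl ethers is neutral, leaves the acetate and aryl OMe groups intact, and touches no stereocentre because none is benzylic.

## Compound list
| # | Name | SMILES | Role |
|---|---|---|---|
| 1 | 4-hydroxy-3,5-dimethoxyphenylacetic acid | COc1cc(CC(=O)O)cc(OC)c1O | starting material |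
| 2 | 2-(4-hydroxy-3,5-dimethoxyphenyl)ethanol | COc1cc(CCO)cc(OC)c1O | intermediate |
| 3 | 2-(4-benzyloxy-3,5-dimethoxyphenyl)ethanol | COc1cc(CCO)cc(OC)c1OCc1ccccc1 | intermediate |
| 4 | homovanillyl alcohol | COc1cc(CCO)ccc1O | starting material |
| 5 | 2-(4-benzyloxy-3-methoxyphenyl)ethanol | COc1cc(CCO)ccc1OCc1ccccc1 | intermediate |
| 6 | TIB ester of 3 | COc1cc(CCOC(=O)c2c(C(C)C)cc(C(C)C)cc2C(C)C)cc(OC)c1OCc1ccccc1 | intermediate |
| 7 | TIB ester of 5 | COc1cc(CCOC(=O)c2c(C(C)C)cc(C(C)C)cc2C(C)C)ccc1OCc1ccccc1 | intermediate |
| 8 | methylboronic acid pinacol ester | CB1OC(C)(C)C(C)(C)O1 | starting material |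
| 9 | (R)-Ar′CH₂CH(CH₃)Bpin, Ar′ = 4-BnO-3,5-(MeO)₂C₆H₂ | B1(OC(C)(C)C(C)(C)O1)[C@H](C)Cc1cc(OC)c(OCc2ccccc2)c(OC)c1 | intermediate |
| 10 | secondary Bpin (2S,3R) | COc1cc(C[C@H](B2OC(C)(C)C(C)(C)O2)[C@H](C)Cc3cc(OC)c(OCc4ccccc4)c(OC)c3)ccc1OCc1ccccc1 | intermediate |
| 11 | chloroiodomethane | ClCI | starting material |
| 12 | primary CH₂Bpin homologue (2S,3R) | COc1cc(C[C@H](CB2OC(C)(C)C(C)(C)O2)[C@H](C)Cc3cc(OC)c(OCc4ccccc4)c(OC)c3)ccc1OCc1ccccc1 | intermediate |
| 13 | (2S,3R)-primary alcohol, bis-OBn | COc1cc(C[C@H](CO)[C@H](C)Cc2cc(OC)c(OCc3ccccc3)c(OC)c2)ccc1OCc1ccccc1 | intermediate |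
| 14 | (2S,3R)-acetate, bis-OBn | COc1cc(C[C@H](COC(C)=O)[C@H](C)Cc2cc(OC)c(OCc3ccccc3)c(OC)c2)ccc1OCc1ccccc1 | intermediate |
| 15 | (2S,3R)-4-(4-hydroxy-3,5-dimethoxyphenyl)-2-(4-hydroxy-3-methoxybenzyl)-3-methylbutyl acetate | COc1cc(C[C@H](COC(C)=O)[C@H](C)Cc2cc(OC)c(O)c(OC)c2)ccc1O | target |

## Totals
Total steps: 11. Longest linear sequence: 9 (Steps 1, 2, 4, 6, 7, 8, 9, 10, 11).

## Three steps most likely to fail
1. **Step 7.** The hindered secondary boronic ester plus a secondary carbenoid may give low conversion, carbenoid decomposition, or poor dr.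
   - Fallback: Matteson route. Convert **9** to its pinanediol ester, add LiCHCl₂, then add 4-benzyloxy-3-methoxybenzylmagnesium chloride, so the C8 centre is set by the diol auxiliary instead of the carbenoid.
2. **Step 6.** Methyl migration from MeBpin may be slow, the yield or er may be poor, or the aryl benzyl ether may interfere with s-BuLi.
   - Fallback: swap the disconnection. Homologate benzylic Ar′CH₂Bpin (Pd-catalysed borylation of the benzyl chloride from **3**) with the lithiated ethyl TIB ester, so the chiral carbenoid supplies the methyl-bearing carbon.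
3. **Step 8.** LiCH₂Cl homologation of the β-branched secondary Bpin may be sluggish or give deboronation.
   - Fallback: Matteson one-carbon homologation with LiCHCl₂. Oxidation of the α-chloroboronate gives the C9 aldehyde directly, which is then reduced with NaBH₄ immediately, before the α-stereocentre can epimerise.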